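The route rests on cutting the aryl ether bond O1–C8a of the flavanone pyranone (ring C) instead of the usual O1–C2 bond. The key step exploits ring A, an acylphloroglucinol in which C5 and C8a both carry oxygen and both lie ortho to the C4 carbonyl; in the precursor one oxygen is a benzyl ether and the other an aryl triflate. A palladium-catalysed intramolecular C–O coupling of the (S)-β-hydroxy ketone, made by a catalytic asymmetric Mukaiyama aldol reaction on the preformed biaryl aldehyde, then closes ring C in one operation. No bond at C2 is made or broken, so its configuration is carried into the flavanone unchanged; neutral hydrogenolysis ends the synthesis.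

Key step: step 8

Assumption: the (S,S)-bisphosphoramide of step 7 is taken to direct the enol ether to the Si face of the aldehyde, which gives the (S)-carbinol; if the sense proves opposite, the (R,R)-catalyst is used and nothing else changes.
Assumption: the C3'–C8'' biaryl axis (three ortho substituents) is taken not to be a stable stereogenic element, as the target formula defines none; intermediates may appear as interconverting rotamers.

Step 1
Reactants: 1 5-hydroxy-7-methoxy-2-(4-methoxyphenyl)-4H-chromen-4-one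
Product: 2 5-(benzyloxy)-7-methoxy-2-(4-methoxyphenyl)-4H-chromen-4-one
Conditions: BnBr, K2CO3, DMF, 70 °C
Reagents that add atoms: benzyl bromide BrCc1ccccc1
Why: Williamson ether synthesis: K2CO3 in hot DMF breaks the hydrogen bond of the chelated 5-OH, the only acidic site, and its phenoxide is benzylated so that ring A later reacts as a 5,7-dialkoxy system.

Step 2
Reactants: 2 5-(benzyloxy)-7-methoxy-2-(4-methoxyphenyl)-4H-chromen-4-one
Product: 3 5-(benzyloxy)-8-iodo-7-methoxy-2-(4-methoxyphenyl)-4H-chromen-4-one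
Conditions: NIS (1.1 equiv), TFA (cat.), MeCN, rt, dark
Reagents that add atoms: N-iodosuccinimide O=C1CCC(=O)N1I
Why: Electrophilic aromatic iodination: with the 5-oxygen alkylated, 5,7-dialkoxychromones are attacked at C8 (para to the 5-alkoxy group, ortho to 7-OMe) in preference to the more crowded C6, and the anisyl and benzyl rings are less activated.

Step 3
Reactants: 4 4-(benzyloxy)-3-bromobenzaldehyde; 3 5-(benzyloxy)-8-iodo-7-methoxy-2-(4-methoxyphenyl)-4H-chromen-4-one
Product: 6 4-(benzyloxy)-3-[5-(benzyloxy)-7-methoxy-2-(4-methoxyphenyl)-4-oxo-4H-chromen-8-yl]benzaldehyde, via pinacol boronate 5 (not isolated)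
Conditions: 4, B2pin2, PdCl2(dppf) (3 mol%), KOAc, 1,4-dioxane, 90 °C; then 3, Pd(OAc)2/SPhos (5 mol%), aq. K3PO4, 90 °C, same flask
Reagents that add atoms: none
Why: Miyaura borylation of the aryl bromide followed in the same flask by Suzuki–Miyaura cross-coupling with the aryl iodide; SPhos-ligated palladium is chosen because the new biaryl bond carries three ortho substituents, and the aldehyde, benzyl ethers and chromone tolerate phosphate base.

Step 4
Reactants: 7 1-(2,6-dihydroxy-4-methoxyphenyl)ethanone
Product: 8 1-[2-(benzyloxy)-6-hydroxy-4-methoxyphenyl]ethanone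
Conditions: BnBr (1.05 equiv), K2CO3, acetone, reflux
Reagents that add atoms: benzyl bromide BrCc1ccccc1
Why: Williamson ether synthesis on a diphenol whose two hydroxyls are equivalent by symmetry; after the first benzylation the remaining hydroxyl is locked in a hydrogen bond to the acetyl carbonyl and is far less nucleophilic, so one equivalent should stop at the monoether.

Step 5
Reactants: 8 1-[2-(benzyloxy)-6-hydroxy-4-methoxyphenyl]ethanone
Product: 9 2-acetyl-3-(benzyloxy)-5-methoxyphenyl trifluoromethanesulfonate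
Conditions: Tf2O, pyridine, CH2Cl2, 0 °C
Reagents that add atoms: trifluoromethanesulfonic anhydride O=S(=O)(OS(=O)(=O)C(F)(F)F)C(F)(F)F
Why: O-Sulfonylation (triflation) of the remaining phenol turns the oxygen on the future C8a into a leaving group for palladium; no other nucleophilic site is present.

Step 6
Reactants: 9 2-acetyl-3-(benzyloxy)-5-methoxyphenyl trifluoromethanesulfonate
Product: 10 3-(benzyloxy)-5-methoxy-2-[1-(trimethylsilyloxy)ethenyl]phenyl trifluoromethanesulfonate
Conditions: TMSOTf, Et3N, CH2Cl2, 0 °C; used crude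
Reagents that add atoms: trimethylsilyl trifluoromethanesulfonate C[Si](C)(C)OS(=O)(=O)C(F)(F)F
Why: Soft enolisation and O-silylation of the methyl ketone (silyl enol ether formation); the acetyl methyl is the only enolisable position and the triflate and benzyl ether are inert to TMSOTf/Et3N.

Step 7
Reactants: 6 4-(benzyloxy)-3-[5-(benzyloxy)-7-methoxy-2-(4-methoxyphenyl)-4-oxo-4H-chromen-8-yl]benzaldehyde; 10 3-(benzyloxy)-5-methoxy-2-[1-(trimethylsilyloxy)ethenyl]phenyl trifluoromethanesulfonate
Product: 12 3-(benzyloxy)-2-[(3S)-3-{4-(benzyloxy)-3-[5-(benzyloxy)-7-methoxy-2-(4-methoxyphenyl)-4-oxo-4H-chromen-8-yl]phenyl}-3-hydroxypropanoyl]-5-methoxyphenyl trifluoromethanesulfonate, via trichlorosilyl ether 11 (not isolated)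
Conditions: SiCl4 (2 equiv), (S,S)-binaphthyldiamine-derived bisphosphoramide with a pentane-1,5-diyl linker (5 mol%), i-Pr2NEt (10 mol%), CH2Cl2, −78 °C; then sat. aq. NaHCO3
Reagents that add atoms: none
Why: Lewis-base-catalysed, SiCl4-mediated Mukaiyama aldol addition: the chiral phosphoramide-bound trichlorosilyl cation activates the aldehyde and blocks its Re face, the enol ether adds to the Si face through an open transition state, and this catalyst control sets the carbinol carbon (future C2) as S.

Step 8
Reactants: 12 3-(benzyloxy)-2-[(3S)-3-{4-(benzyloxy)-3-[5-(benzyloxy)-7-methoxy-2-(4-methoxyphenyl)-4-oxo-4H-chromen-8-yl]phenyl}-3-hydroxypropanoyl]-5-methoxyphenyl trifluoromethanesulfonate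
Product: 13 (2S)-5-(benzyloxy)-2-{4-(benzyloxy)-3-[5-(benzyloxy)-7-methoxy-2-(4-methoxyphenyl)-4-oxo-4H-chromen-8-yl]phenyl}-7-methoxy-2,3-dihydro-4H-chromen-4-one
Conditions: Pd(OAc)2 (5 mol%), 2-(di-tert-butylphosphino)-1,1'-binaphthyl (6 mol%), K3PO4, toluene, 60 °C
Reagents that add atoms: none
Why: Buchwald–Hartwig-type intramolecular etherification: zerovalent palladium inserts into the C8a–OTf bond, which the ortho C4 carbonyl makes reactive, the carbinol is deprotonated on the metal by K3PO4, and C(sp2)–O reductive elimination forms the O1–C8a aryl ether. The closest known reaction type is the palladium-catalysed cyclisation of aryl halides bearing a secondary alcohol to chromans, which runs with retention at the carbinol carbon. Ring C is the only ring closed; it is a six-membered ring formed by reductive elimination from a seven-membered aryl(alkoxo)palladium chelate, a formal 6-exo closure onto the arene. No new stereocentre is formed, and C2 keeps its S configuration because none of its four bonds is broken. The step needs chemoselectivity for reductive elimination over beta-hydride elimination and over base-induced dehydration or retro-aldol cleavage, which the bulky electron-rich phosphine, the short tether and a weak, insoluble base in toluene are meant to secure. It is regiospecific because C8a alone carries the triflate, its twin C5 being masked as a benzyl ether.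

Step 9
Reactants: 13 (2S)-5-(benzyloxy)-2-{4-(benzyloxy)-3-[5-(benzyloxy)-7-methoxy-2-(4-methoxyphenyl)-4-oxo-4H-chromen-8-yl]phenyl}-7-methoxy-2,3-dihydro-4H-chromen-4-one
Product: 14 (2S)-5-hydroxy-2-{4-hydroxy-3-[5-hydroxy-7-methoxy-2-(4-methoxyphenyl)-4-oxo-4H-chromen-8-yl]phenyl}-7-methoxy-2,3-dihydro-4H-chromen-4-one
Conditions: H2 (1 atm), 10% Pd/C, EtOAc/THF, rt
Reagents that add atoms: none
Why: Catalytic hydrogenolysis of the three aryl benzyl ethers under neutral conditions, which neither open nor epimerise the flavanone; the reaction is stopped after uptake of three equivalents of hydrogen so that the chromone double bond, the C4 ketone and the benzylic C2–O1 bond are spared.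

Compound list
1 | 5-hydroxy-7-methoxy-2-(4-methoxyphenyl)-4H-chromen-4-one (apigenin 7,4'-dimethyl ether) | COc1ccc(-c2cc(=O)c3c(O)cc(OC)cc3o2)cc1 | starting material
2 | 5-(benzyloxy)-7-methoxy-2-(4-methoxyphenyl)-4H-chromen-4-one | COc1ccc(-c2cc(=O)c3c(OCc4ccccc4)cc(OC)cc3o2)cc1 | intermediate
3 | 5-(benzyloxy)-8-iodo-7-methoxy-2-(4-methoxyphenyl)-4H-chromen-4-one | COc1ccc(-c2cc(=O)c3c(OCc4ccccc4)cc(OC)c(I)c3o2)cc1 | intermediate
4 | 4-(benzyloxy)-3-bromobenzaldehyde | O=Cc1ccc(OCc2ccccc2)c(Br)c1 | starting material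
5 | 4-(benzyloxy)-3-(4,4,5,5-tetramethyl-1,3,2-dioxaborolan-2-yl)benzaldehyde (not isolated) | O=Cc1ccc(OCc2ccccc2)c(B2OC(C)(C)C(C)(C)O2)c1 | intermediate
6 | 4-(benzyloxy)-3-[5-(benzyloxy)-7-methoxy-2-(4-methoxyphenyl)-4-oxo-4H-chromen-8-yl]benzaldehyde | COc1ccc(-c2cc(=O)c3c(OCc4ccccc4)cc(OC)c(-c4cc(C=O)ccc4OCc4ccccc4)c3o2)cc1 | intermediate
7 | 1-(2,6-dihydroxy-4-methoxyphenyl)ethanone | CC(=O)c1c(O)cc(OC)cc1O | starting material
8 | 1-[2-(benzyloxy)-6-hydroxy-4-methoxyphenyl]ethanone | CC(=O)c1c(O)cc(OC)cc1OCc1ccccc1 | intermediate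
9 | 2-acetyl-3-(benzyloxy)-5-methoxyphenyl trifluoromethanesulfonate | CC(=O)c1c(OS(=O)(=O)C(F)(F)F)cc(OC)cc1OCc1ccccc1 | intermediate
10 | 3-(benzyloxy)-5-methoxy-2-[1-(trimethylsilyloxy)ethenyl]phenyl trifluoromethanesulfonate | C=C(O[Si](C)(C)C)c1c(OS(=O)(=O)C(F)(F)F)cc(OC)cc1OCc1ccccc1 | intermediate
11 | (S)-trichlorosilyl ether of aldol 12 (not isolated) | COc1ccc(-c2cc(=O)c3c(OCc4ccccc4)cc(OC)c(-c4cc([C@@H](O[Si](Cl)(Cl)Cl)CC(=O)c5c(OS(=O)(=O)C(F)(F)F)cc(OC)cc5OCc5ccccc5)ccc4OCc4ccccc4)c3o2)cc1 | intermediate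
12 | 3-(benzyloxy)-2-[(3S)-3-{4-(benzyloxy)-3-[5-(benzyloxy)-7-methoxy-2-(4-methoxyphenyl)-4-oxo-4H-chromen-8-yl]phenyl}-3-hydroxypropanoyl]-5-methoxyphenyl trifluoromethanesulfonate | COc1ccc(-c2cc(=O)c3c(OCc4ccccc4)cc(OC)c(-c4cc([C@@H](O)CC(=O)c5c(OS(=O)(=O)C(F)(F)F)cc(OC)cc5OCc5ccccc5)ccc4OCc4ccccc4)c3o2)cc1 | intermediate
13 | (2S)-5-(benzyloxy)-2-{4-(benzyloxy)-3-[5-(benzyloxy)-7-methoxy-2-(4-methoxyphenyl)-4-oxo-4H-chromen-8-yl]phenyl}-7-methoxy-2,3-dihydro-4H-chromen-4-one | COc1ccc(-c2cc(=O)c3c(OCc4ccccc4)cc(OC)c(-c4cc([C@@H]5CC(=O)c6c(OCc7ccccc7)cc(OC)cc6O5)ccc4OCc4ccccc4)c3o2)cc1 | intermediate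
14 | (2S)-5-hydroxy-2-{4-hydroxy-3-[5-hydroxy-7-methoxy-2-(4-methoxyphenyl)-4-oxo-4H-chromen-8-yl]phenyl}-7-methoxy-2,3-dihydro-4H-chromen-4-one | COc1ccc(-c2cc(=O)c3c(O)cc(OC)c(-c4cc([C@@H]5CC(=O)c6c(O)cc(OC)cc6O5)ccc4O)c3o2)cc1 | target

Total step count: 9. Longest linear sequence: 6 steps (steps 1, 2, 3, 7, 8, 9; the branch through steps 4, 5, 6, 7, 8, 9 is equally long).

Steps most likely to fail

Step 8 (key ring closure). Base-induced dehydration or retro-aldol cleavage of the β-hydroxy ketone may outrun the ring closure, and beta-hydride elimination at the palladium alkoxide may compete with reductive elimination. Enantiopurity may also erode through reversible E1cB ring opening of the flavanone once it is formed. The fallback takes the ketone out of play during the closure of the same O1–C8a bond. It sets out from 12: a Narasaka–Prasad reduction (Et2BOMe, NaBH4, THF/MeOH, −78 °C) should give the syn-1,3-diol F1, which has no acidic α-hydrogens and cannot cleave by retro-aldol. The same palladium-catalysed C–O coupling, now free to use Cs2CO3 at 80 °C, should give the (2S,4R)-flavan-4-ol F2; only the C2 hydroxyl can reach C8a, since the C4 hydroxyl would have to close a four-membered ring. Oxidation of the benzylic C4 alcohol with Dess–Martin periodinane then returns to the route at 13.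

Step 7 (asymmetric aldol). Facial selectivity may be insufficient, an uncatalysed background addition may intervene, or the chromone carbonyl may bind the silicon Lewis acid and slow turnover. The fallback sets the stereocentre by reduction instead of C–C bond formation. It sets out from 6 and 10: a BF3·OEt2-promoted Mukaiyama aldol addition gives the racemic aldol F3, and Dess–Martin oxidation gives the 1,3-diketone F4. Noyori–Ikariya asymmetric transfer hydrogenation with RuCl[(S,S)-TsDPEN](p-cymene) in HCO2H/Et3N should reduce only the unhindered ring B carbonyl, because the other is flanked by OTf and OBn and twisted out of conjugation. By the established sense for aryl ketones this should give the (S)-alcohol, coming back to the route at 12.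

Step 3 (one-flask borylation and hindered biaryl coupling). The ortho-alkoxy arylboronate may protodeboronate under aqueous base, and transmetalation to the doubly ortho-substituted C8 may be slow. The fallback is a base-free Stille coupling. It sets out from 4: Pd(PPh3)4-catalysed stannylation with hexabutylditin in toluene at 110 °C gives the arylstannane F5, which is coupled with 3 under Pd(PPh3)4/CuI/CsF in DMF at 60 °C and comes back to the route at 6.

Further compounds
F1 | step 8 | (1R,3S)-1-[2-(benzyloxy)-4-methoxy-6-(trifluoromethanesulfonyloxy)phenyl]-3-{4-(benzyloxy)-3-[5-(benzyloxy)-7-methoxy-2-(4-methoxyphenyl)-4-oxo-4H-chromen-8-yl]phenyl}propane-1,3-diol (syn-diol) | COc1ccc(-c2cc(=O)c3c(OCc4ccccc4)cc(OC)c(-c4cc([C@@H](O)C[C@@H](O)c5c(OS(=O)(=O)C(F)(F)F)cc(OC)cc5OCc5ccccc5)ccc4OCc4ccccc4)c3o2)cc1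
F2 | step 8 | (2S,4R)-5-(benzyloxy)-2-{4-(benzyloxy)-3-[5-(benzyloxy)-7-methoxy-2-(4-methoxyphenyl)-4-oxo-4H-chromen-8-yl]phenyl}-7-methoxy-3,4-dihydro-2H-chromen-4-ol | COc1ccc(-c2cc(=O)c3c(OCc4ccccc4)cc(OC)c(-c4cc([C@@H]5C[C@@H](O)c6c(OCc7ccccc7)cc(OC)cc6O5)ccc4OCc4ccccc4)c3o2)cc1
F3 | step 7 | racemic aldol corresponding to 12 | COc1ccc(-c2cc(=O)c3c(OCc4ccccc4)cc(OC)c(-c4cc(C(O)CC(=O)c5c(OS(=O)(=O)C(F)(F)F)cc(OC)cc5OCc5ccccc5)ccc4OCc4ccccc4)c3o2)cc1
F4 | step 7 | 3-(benzyloxy)-2-(3-{4-(benzyloxy)-3-[5-(benzyloxy)-7-methoxy-2-(4-methoxyphenyl)-4-oxo-4H-chromen-8-yl]phenyl}-3-oxopropanoyl)-5-methoxyphenyl trifluoromethanesulfonate (1,3-diketone) | COc1ccc(-c2cc(=O)c3c(OCc4ccccc4)cc(OC)c(-c4cc(C(=O)CC(=O)c5c(OS(=O)(=O)C(F)(F)F)cc(OC)cc5OCc5ccccc5)ccc4OCc4ccccc4)c3o2)cc1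
F5 | step 3 | 4-(benzyloxy)-3-(tributylstannyl)benzaldehyde | O=Cc1ccc(OCc2ccccc2)c([Sn](CCCC)(CCCC)CCCC)c1
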